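**Retrosynthetic overview**
1. Target 16 ⇒ aryl iodide 10 + chiral alkylzinc 15 (sp2–sp3 Negishi coupling). The side-chain stereocentre comes from bromide 14, made by a copper-catalysed SN2′ alkylation of dibromide 12 with Grignard 13.
2. 10 ⇒ dihydrobenzofuran 9 (iodination of the last free ring A carbon) ⇒ ortho-prenylphenol 7 by the key step: the O–C2 bond of the dihydrofuran is closed by a phenol-directed enantioselective epoxidation and 5-exo opening, which sets C2.
3. 7 ⇒ 6 (4-O-methylation) ⇒ 4 (C-prenylation) ⇒ phloroglucinol 1 + 3-hydroxybenzonitrile 2 (Hoesch acylation).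
4. Ring order: rings A and B are bought as arenes and joined first (step 1); ring C (the dihydrofuran) is the only ring built, in step 4.

Assumption: the ligand enantiomer named in step 4 is taken to give the sense of induction stated; if a pilot run shows the opposite sense, the mirror-image ligand is used. In step 6, the ligand enantiomer that furnishes (S)-14 in a pilot run is the one used.

**Route**

Step 1
Reactants: 1 phloroglucinol (benzene-1,3,5-triol); 2 3-hydroxybenzonitrile
Product: 4 (3-hydroxyphenyl)(2,4,6-trihydroxyphenyl)methanone, via ketiminium chloride 3 (not isolated)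
Conditions: ZnCl2, HCl (g), Et2O, 0 °C to rt; then H2O, 100 °C
Reagents that add atoms: water, O
Why: Houben–Hoesch acylation: the nitrile activated by HCl/ZnCl2 attacks the very electron-rich phloroglucinol once (the ketiminium salt deactivates the ring against a second acylation) and hydrolysis gives the ketone; no stereocentre is formed.

Step 2
Reactants: 4 (3-hydroxyphenyl)(2,4,6-trihydroxyphenyl)methanone; 5 prenyl bromide (1-bromo-3-methylbut-2-ene)
Product: 6 (3-hydroxyphenyl)[2,4,6-trihydroxy-3-(3-methylbut-2-en-1-yl)phenyl]methanone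
Conditions: DBU (1.1 equiv), THF, 0 °C to rt
Reagents that add atoms: none
Why: C-alkylation of the ambident acylphloroglucinol monoanion (C-prenylation) in a weakly polar medium: one equivalent of DBU deprotonates only the acidic ring A, whose C3 and C5 are equivalent, so a single mono-C-prenyl product forms beside separable O- and bis-alkylated material; the less acidic ring B phenol stays protonated.

Step 3
Reactants: 6 (3-hydroxyphenyl)[2,4,6-trihydroxy-3-(3-methylbut-2-en-1-yl)phenyl]methanone
Product: 7 [2,6-dihydroxy-4-methoxy-3-(3-methylbut-2-en-1-yl)phenyl](3-hydroxyphenyl)methanone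
Conditions: Me2SO4 (1.05 equiv), K2CO3 (1.1 equiv), acetone, rt
Reagents that add atoms: dimethyl sulfate, COS(=O)(=O)OC
Why: Williamson O-methylation under acidity control: the 4-OH (para to the carbonyl, not chelated) is the most acidic hydroxyl, so one equivalent of base and Me2SO4 methylates it in preference to the two carbonyl-chelated ortho-OH groups and the less acidic ring B phenol.

Step 4
Reactants: 7 [2,6-dihydroxy-4-methoxy-3-(3-methylbut-2-en-1-yl)phenyl](3-hydroxyphenyl)methanone
Product: 9 [(2S)-6-hydroxy-2-(2-hydroxypropan-2-yl)-4-methoxy-2,3-dihydro-1-benzofuran-7-yl](3-hydroxyphenyl)methanone, via (R)-epoxide 8 (not isolated)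
Conditions: Hf(OtBu)4 (10 mol%), (1S,2S)-N,N′-dihydroxy-N,N′-bis(diphenylacetyl)cyclohexane-1,2-diamine (11 mol%), PhCMe2OOH (1.5 equiv), DMPU (20 mol%), 4 Å MS, toluene, 0 °C; then K2CO3, MeOH, rt
Reagents that add atoms: cumene hydroperoxide, CC(C)(OO)c1ccccc1
Why: Proposed new method: phenol-directed enantioselective epoxidation–cycloetherification, in which the ortho-acylphenol of 7 binds the tetravalent hafnium bishydroxamate as a phenoxide (the ketone serving as second donor), the cumyl peroxide on the same metal delivers oxygen to one face of the prenyl alkene four atoms away to give (R)-epoxide 8, and the phenoxide (metal-bound, then carbonate-generated) opens it 5-exo-tet at the secondary carbon with inversion, closing ring C and setting C2 as (S); the closest known reactions are the hydroxyl-directed hafnium or zirconium bishydroxamic acid epoxidation of homoallylic and bishomoallylic alcohols and the base-mediated 5-exo opening of ortho-prenylphenol epoxides, but a free phenol has not been used as the directing group.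

Step 5
Reactants: 9 [(2S)-6-hydroxy-2-(2-hydroxypropan-2-yl)-4-methoxy-2,3-dihydro-1-benzofuran-7-yl](3-hydroxyphenyl)methanone
Product: 10 [(2S)-6-hydroxy-2-(2-hydroxypropan-2-yl)-5-iodo-4-methoxy-2,3-dihydro-1-benzofuran-7-yl](3-hydroxyphenyl)methanone
Conditions: NIS (1.05 equiv), MeCN, 0 °C
Reagents that add atoms: N-iodosuccinimide, O=C1CCC(=O)N1I
Why: Electrophilic aromatic iodination at C5, the only unsubstituted ring A carbon and one activated by three oxygen substituents (ortho OH, ortho OMe, para ether O), while ring B is deactivated by the carbonyl; the C2 stereocentre is untouched.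

Step 6
Reactants: 11 4-bromo-2-methylbut-1-ene; 12 (E)-1,4-dibromo-2-methylbut-2-ene
Product: 14 (3S)-3-(bromomethyl)-2,6-dimethylhepta-1,6-diene, via Grignard reagent 13 (not isolated)
Conditions: Mg, Et2O, rt; then 12, CuBr·SMe2 (3 mol%), BINOL N,N-bis(1-phenylethyl)phosphoramidite (6 mol%, axis and both centres of like configuration, enantiomer giving (S)-14), CH2Cl2, −78 °C, slow addition of 13
Reagents that add atoms: none
Why: Copper-catalysed asymmetric allylic alkylation (SN2′) of a 1,4-dihalobut-2-ene: the alkylcopper adds anti at the less substituted alkene carbon (CH) with loss of the bromide on the CH2 next to C(Me), reductive elimination from the trivalent copper allyl intermediate gives the branched isopropenyl product with the second C–Br bond intact, and the chiral phosphoramidite sets the (S) centre.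

Step 7
Reactants: 10 [(2S)-6-hydroxy-2-(2-hydroxypropan-2-yl)-5-iodo-4-methoxy-2,3-dihydro-1-benzofuran-7-yl](3-hydroxyphenyl)methanone; 14 (3S)-3-(bromomethyl)-2,6-dimethylhepta-1,6-diene
Product: 16 [(2S)-6-hydroxy-2-(2-hydroxypropan-2-yl)-4-methoxy-5-[(2R)-5-methyl-2-(prop-1-en-2-yl)hex-5-en-1-yl]-2,3-dihydro-1-benzofuran-7-yl](3-hydroxyphenyl)methanone, via alkylzinc bromide 15 (not isolated)
Conditions: Zn dust, LiCl, cat. I2, THF, 50 °C; then 10, Pd(OAc)2 (5 mol%), SPhos (10 mol%), THF, rt to 50 °C, slow addition of 15 (2.5 equiv); aq NH4Cl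
Reagents that add atoms: none
Why: Negishi sp2–sp3 cross-coupling: zinc inserts into the primary C–Br bond without touching the adjacent stereocentre, the alkylzinc tolerates the ketone and (on slow addition) the free OH groups, and the bulky biarylphosphine on zerovalent palladium lets the di-ortho-substituted iodide couple and favours reductive elimination over β-hydride elimination; the side-chain centre is retained and is named (R) in 16 only because the CIP priorities change.

**Compound list**
1 | phloroglucinol (benzene-1,3,5-triol) | Oc1cc(O)cc(O)c1 | starting material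
2 | 3-hydroxybenzonitrile | N#Cc1cccc(O)c1 | starting material
3 | (3-hydroxyphenyl)(2,4,6-trihydroxyphenyl)methaniminium chloride (formed in the flask) | [NH2+]=C(c1cccc(O)c1)c1c(O)cc(O)cc1O.[Cl-] | intermediate
4 | (3-hydroxyphenyl)(2,4,6-trihydroxyphenyl)methanone | O=C(c1cccc(O)c1)c1c(O)cc(O)cc1O | intermediate
5 | prenyl bromide (1-bromo-3-methylbut-2-ene) | CC(C)=CCBr | starting material
6 | (3-hydroxyphenyl)[2,4,6-trihydroxy-3-(3-methylbut-2-en-1-yl)phenyl]methanone | CC(C)=CCc1c(O)cc(O)c(C(=O)c2cccc(O)c2)c1O | intermediate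
7 | [2,6-dihydroxy-4-methoxy-3-(3-methylbut-2-en-1-yl)phenyl](3-hydroxyphenyl)methanone | COc1cc(O)c(C(=O)c2cccc(O)c2)c(O)c1CC=C(C)C | intermediate
8 | [3-{[(2R)-3,3-dimethyloxiran-2-yl]methyl}-2,6-dihydroxy-4-methoxyphenyl](3-hydroxyphenyl)methanone (formed in the flask) | CC1(C)O[C@@H]1Cc1c(OC)cc(O)c(C(=O)c2cccc(O)c2)c1O | intermediate
9 | [(2S)-6-hydroxy-2-(2-hydroxypropan-2-yl)-4-methoxy-2,3-dihydro-1-benzofuran-7-yl](3-hydroxyphenyl)methanone | COc1cc(O)c(C(=O)c2cccc(O)c2)c2c1C[C@@H](C(C)(C)O)O2 | intermediate
10 | [(2S)-6-hydroxy-2-(2-hydroxypropan-2-yl)-5-iodo-4-methoxy-2,3-dihydro-1-benzofuran-7-yl](3-hydroxyphenyl)methanone | COc1c(I)c(O)c(C(=O)c2cccc(O)c2)c2c1C[C@@H](C(C)(C)O)O2 | intermediate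
11 | 4-bromo-2-methylbut-1-ene | C=C(C)CCBr | starting material
12 | (E)-1,4-dibromo-2-methylbut-2-ene | BrC/C(C)=C/CBr | starting material
13 | (3-methylbut-3-en-1-yl)magnesium bromide (formed in the flask) | C=C(C)CC[Mg]Br | intermediate
14 | (3S)-3-(bromomethyl)-2,6-dimethylhepta-1,6-diene | C=C(C)CC[C@H](CBr)C(=C)C | intermediate
15 | [(2S)-5-methyl-2-(prop-1-en-2-yl)hex-5-en-1-yl]zinc bromide (formed in the flask) | C=C(C)CC[C@H](C[Zn]Br)C(=C)C | intermediate
16 | [(2S)-6-hydroxy-2-(2-hydroxypropan-2-yl)-4-methoxy-5-[(2R)-5-methyl-2-(prop-1-en-2-yl)hex-5-en-1-yl]-2,3-dihydro-1-benzofuran-7-yl](3-hydroxyphenyl)methanone | C=C(C)CC[C@H](Cc1c(O)c(C(=O)c2cccc(O)c2)c2c(c1OC)C[C@@H](C(C)(C)O)O2)C(=C)C | target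

**Step count**
Total steps: 7. Longest linear sequence: 6 (steps 1, 2, 3, 4, 5 and 7); step 6 is a one-step side branch.

**The three steps most likely to fail**

Step 4 (the proposed new method). The polyphenolic substrate may tie up the hafnium catalyst, the phenol may direct poorly (low ee), or the metal-bound epoxide may open 6-endo to a chromanol. The fallback uses known chemistry; it sets out from 7 and comes back to the route at 9. The three phenols of 7 are silylated (t-BuMe2SiOTf, 2,6-lutidine, CH2Cl2) to the tris(tert-butyldimethylsilyl) ether F1. Shi epoxidation of its single alkene (D-fructose-derived ketone, KHSO5 as the triple salt 2KHSO5·KHSO4·K2SO4, K2CO3 buffer, MeCN/dimethoxymethane/water, 0 °C) gives the (R)-epoxide F2. Bu4NF in THF then removes the silyl groups, and the freed ortho-phenoxide opens the epoxide 5-exo with inversion to give 9.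

Step 7. The iodide is flanked by OH and OMe and the alkylzinc is β-branched, so coupling may be slow and lose out to protonation of 15 or to β-hydride elimination. The fallback builds the side-chain stereocentre on the arene instead of bringing it in; it sets out from 10 and comes back at 16 (step 6 is then not needed). Heck-type arylation of commercial 2-methyl-2-vinyloxirane with 10 (Pd(OAc)2, NaHCO3, Bu4NCl, DMF, 60 °C; insertion then β-oxygen elimination) gives the (E)-allylic alcohol F7. PPh3/N-chlorosuccinimide in THF converts only the primary allylic hydroxyl into the (E)-allylic chloride F8. A copper-catalysed enantioselective SN2′ alkylation of F8 with excess Grignard 13 (CuBr·SMe2, chiral phosphoramidite, CH2Cl2, −78 °C; three equivalents are used up by the OH groups) then gives 16 directly.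

Step 6. The 2-methyl group on the dibromide may lower the ee, and attack at the other bromide or direct SN2 substitution may compete. The fallback replaces the catalytic step by an auxiliary-controlled alkylation. It does not use 11 or 12: it sets out from commercial (S)-4-benzyloxazolidin-2-one, 3-methylbut-2-enoyl chloride and 3-methylbut-3-en-1-ol, and comes back to the route at 14. Acylation of the lithiated auxiliary (n-BuLi, THF, −78 °C) gives the senecioyl imide F3. The alcohol is converted with Tf2O/2,6-lutidine into 3-methylbut-3-en-1-yl triflate F4. The sodium dienolate of F3 (NaN(SiMe3)2, THF, −78 °C) is alkylated at the α-carbon by F4 on the face away from the benzyl group to give the deconjugated alkylated imide F5. LiBH4 cleaves the auxiliary to the (S)-alcohol F6, and CBr4/PPh3 gives 14.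

**Further compounds**
F1 | step 4 | [2,6-bis{[tert-butyl(dimethyl)silyl]oxy}-4-methoxy-3-(3-methylbut-2-en-1-yl)phenyl](3-{[tert-butyl(dimethyl)silyl]oxy}phenyl)methanone | COc1cc(O[Si](C)(C)C(C)(C)C)c(C(=O)c2cccc(O[Si](C)(C)C(C)(C)C)c2)c(O[Si](C)(C)C(C)(C)C)c1CC=C(C)C
F2 | step 4 | [2,6-bis{[tert-butyl(dimethyl)silyl]oxy}-3-{[(2R)-3,3-dimethyloxiran-2-yl]methyl}-4-methoxyphenyl](3-{[tert-butyl(dimethyl)silyl]oxy}phenyl)methanone | COc1cc(O[Si](C)(C)C(C)(C)C)c(C(=O)c2cccc(O[Si](C)(C)C(C)(C)C)c2)c(O[Si](C)(C)C(C)(C)C)c1C[C@H]1OC1(C)C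
F3 | step 6 | (4S)-4-benzyl-3-(3-methylbut-2-enoyl)-1,3-oxazolidin-2-one | CC(C)=CC(=O)N1[C@@H](Cc2ccccc2)COC1=O
F4 | step 6 | 3-methylbut-3-en-1-yl trifluoromethanesulfonate | C=C(C)CCOS(=O)(=O)C(F)(F)F
F5 | step 6 | (4S)-4-benzyl-3-[(2S)-5-methyl-2-(prop-1-en-2-yl)hex-5-enoyl]-1,3-oxazolidin-2-one | C=C(C)CC[C@H](C(=O)N1[C@@H](Cc2ccccc2)COC1=O)C(=C)C
F6 | step 6 | (2S)-5-methyl-2-(prop-1-en-2-yl)hex-5-en-1-ol | C=C(C)CC[C@H](CO)C(=C)C
F7 | step 7 | [(2S)-6-hydroxy-5-[(2E)-4-hydroxy-3-methylbut-2-en-1-yl]-2-(2-hydroxypropan-2-yl)-4-methoxy-2,3-dihydro-1-benzofuran-7-yl](3-hydroxyphenyl)methanone | COc1c(C/C=C(\C)CO)c(O)c(C(=O)c2cccc(O)c2)c2c1C[C@@H](C(C)(C)O)O2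
F8 | step 7 | [(2S)-5-[(2E)-4-chloro-3-methylbut-2-en-1-yl]-6-hydroxy-2-(2-hydroxypropan-2-yl)-4-methoxy-2,3-dihydro-1-benzofuran-7-yl](3-hydroxyphenyl)methanone | COc1c(C/C=C(\C)CCl)c(O)c(C(=O)c2cccc(O)c2)c2c1C[C@@H](C(C)(C)O)O2
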